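At early times the coupling partner in these flasks is free, and I want a number for what the target is worth once that partner has gone over to the dormant form.

all flasks: substrate 0.25 M; coupling partner 0.300 M; catalyst 0.50 mM; time 20 s

| flask | temperature |
|---|---|
| Friday's | 70 °C |
| Thursday's | 10 °C |
| Monday's | 40 °C |

- which flask leads in amount of target, in percent of the substrate charged ("all alike" within 1.5 percentage points) (Friday's / Thursday's / Monday's / all alike)
- how much target is there at the end, in percent of the substrate charged: Friday's
- how much target is there at the end, in percent of the substrate charged: Thursday's
- how much target is there at the end, in percent of the substrate charged: Monday's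

    coupling partner ⇌ dormant form (K1 = 24, k1 = 1.1 s⁻¹, Ea1 = 69.0 kJ mol⁻¹, ΔH1 = 11.0 kJ mol⁻¹)
    substrate + coupling partner + catalyst ⇌ target + catalyst, rate k2*[substrate]*[coupling partner]*[catalyst] forward; the back reaction follows from the equilibrium constant (K2 = 0.48 M⁻¹, k2 = 7100 M⁻² s⁻¹, Ea2 = 30.0 kJ mol⁻¹, ΔH2 = −69.0 kJ mol⁻¹)
    catalyst + target ⇌ idle complex (K3 = 5.6 M⁻¹, k3 = 0.54 M⁻¹ s⁻¹, Ea3 = 53.0 kJ mol⁻¹, ΔH3 = −35.0 kJ mol⁻¹)
    target + catalyst ⇌ isomer of the product + catalyst, rate k4*[catalyst]*[target] forward; the back reaction follows from the equilibrium constant (K4 = 2.9, k4 = 52 M⁻¹ s⁻¹, Ea4 = 44.0 kJ mol⁻¹, ΔH4 = 25.0 kJ mol⁻¹)
    (constants at 40 °C)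

- amounts and yields of target count idle complex too
- all constants are for 40 °C and move with temperature by the activation energies and enthalpies

Two extreme flasks can be solved in the head. In the first, the dormant form does not exist, and target follows the equilibrium of the coupling step, with [target] = K[substrate][coupling partner]. In the second, the partner has finished its equilibrium with the dormant form. Free partner is then a share, one over one plus the dormant constant, of what is not in target, so the same equation holds with a smaller constant.

Take Thursday's flask. Its coupling constant rises to 7.96 M⁻¹ and its dormant constant falls to 15.3. The first extreme, solved as a quadratic, gives a ceiling of 56.0 %. The coupling constant divided by one plus the dormant constant is 0.487 M⁻¹, and this drained constant, the apparent equilibrium constant of the coupling step, is what I carry. It gives Thursday's a drained yield of 11.7 %.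

Friday's coupling constant is 0.0473 M⁻¹ and its dormant constant 34.7, so its drained constant is 0.00132 M⁻¹. Monday's is 0.0192 M⁻¹. With substrate barely touched, the drained yield is the drained constant times the partner charge: 0.0397 % for Friday's and 0.576 % for Monday's. In powers of ten these are −3.40 and −2.24.

Where a flask lies between its extremes depends on the half-life of the drain. That is 0.0604 s in Friday's and 0.605 s in Monday's, far shorter than the 20 s of the run, so I put both on their drained yields. Thursday's drain has a half-life of 9.80 s, so the run lasts 2.04 half-lives. If the gap between ceiling and drained yield shrinks at that pace, Thursday's ends near 22.4 %, more than the other two. The drain reaches free partner and not partner held in target, so I take this as a low mark.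

The forecast also names Thursday's, with 0.04 % for Friday's, 32 % for Thursday's and 0.55 % for Monday's, on the ground that at the cold end “the drain to the dormant form is slow”. Its Thursday's figure stands above mine.

The simulation gives Thursday's the lead, with 0.0397 % in Friday's, 36.0 % in Thursday's and 0.564 % in Monday's. On Friday's figure the largest single effect is the back reaction of target to substrate and coupling partner : with it struck out, Friday's reads 21.6 % against 0.0397 %, and Friday's drained constant of 0.00132 M⁻¹ had given 0.0397 %. The drained constant holds no catalyst, and Friday's neighbour with 0.0013 M of catalyst reads 0.0397 %.

The constants used here stand for no real mixture; the run is a simulation.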